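## Retrosynthetic overview

1. The target is a C2-symmetric head-to-tail dimer of two 3-methylquinolizidin-2-ones (each half numbered C1–C4, N5, C6–C9, C9a), joined by two pentamethylene chains (C9 to C1 of the other half) in a 16-membered carbocycle.
2. Enabling feature: in each ring A (N5–C4–C3–C2–C1–C9a) the ketone carbon C2 carries C3H(CH3)–C4H2–N5, which is an N-allyl group at a lower oxidation level, and C1 and C3 are both α to C2. An ester carbon on C1 therefore lies six atoms (C2–C1–C9a–N5–C4–C3) from the inner alkene carbon.
3. Key disconnection C2–C3, both halves at once: two-fold intramolecular Kulinkovich cyclopropanation of the bis(N-allyl β-amino ester) 18 closes both rings A as strained 3-azabicyclo[4.1.0]heptan-6-ols (19). Base-induced strain release then cleaves C2–CH2 to give C2=O and the C3 methyl, and C1/C3 equilibrate to the all-equatorial target.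
4. Before that: rings B by two-fold amine–ketone condensation and C9-controlled reduction (C9a) on the macrocyclic bis(β-keto ester) 14; the 16-membered ring by head-to-tail cyclodimerisation of the ω-iodo β-keto ester 12 (C1 alkylation).
5. C9, the only stereocentre not relayed, is set by Ir-catalysed asymmetric hydrogenation of alkylidene lactam 6, made from N-Boc-2-piperidone. Ring order: 16-membered carbocycle, then rings B, then rings A.

Key step: step 12

Remark: the SMILES is read as the C2-symmetric isomer with 1R,3S,9S,9aR in both halves (ring A all-equatorial, C9–H cis to C9a–H); the lettering C1…C9a above is used for all intermediates.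

## Route

Step 1
Reactants: 1 5-chloropentan-1-ol
Product: 2 5-chloropentanal
Conditions: TEMPO (10 mol %), PhI(OAc)2, CH2Cl2, rt
Reagents that add atoms: none
Why: TEMPO/PhI(OAc)2 oxidation of a primary alcohol stops at the aldehyde and leaves the alkyl chloride untouched.

Step 2
Reactants: 3 tert-butyl 2-oxopiperidine-1-carboxylate; 2 5-chloropentanal
Product: 4 tert-butyl 3-(5-chloro-1-hydroxypentyl)-2-oxopiperidine-1-carboxylate (diastereomer mixture)
Conditions: LiN(SiMe3)2, THF, −78 °C; then 2, −78 °C; aq NH4Cl at −78 °C
Reagents that add atoms: none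
Why: Lithium enolate aldol addition of an N-acyl lactam, quenched cold to suppress N-to-O Boc transfer; both new stereocentres are removed in step 3.

Step 3
Reactants: 4 tert-butyl 3-(5-chloro-1-hydroxypentyl)-2-oxopiperidine-1-carboxylate
Product: 6 tert-butyl (3E)-3-(5-chloropentylidene)-2-oxopiperidine-1-carboxylate, via aldol mesylate 5 (not isolated)
Conditions: MsCl, Et3N, CH2Cl2, 0 °C; then DBU, rt
Reagents that add atoms: none
Why: Mesylation and E1cB elimination should give the conjugated exocyclic alkene as the thermodynamically preferred E isomer.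

Step 4
Reactants: 6 tert-butyl (3E)-3-(5-chloropentylidene)-2-oxopiperidine-1-carboxylate
Product: 7 tert-butyl (3S)-3-(5-chloropentyl)-2-oxopiperidine-1-carboxylate
Conditions: H2 (30 bar), [Ir(cod)(L*)][B(3,5-(CF3)2C6H3)4] (1 mol %; L* = one enantiomer of a spiro phosphine–oxazoline P,N ligand), CH2Cl2, rt
Reagents that add atoms: none
Why: Asymmetric hydrogenation of an exocyclic α-alkylidene lactam with a cationic iridium P,N catalyst, a substrate class for which these catalysts are highly enantioselective, sets C9; the ligand enantiomer is chosen, and its sense checked on the first batch, to give S.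

Step 5
Reactants: 7 tert-butyl (3S)-3-(5-chloropentyl)-2-oxopiperidine-1-carboxylate
Product: 8 (2S)-2-[3-(tert-butoxycarbonylamino)propyl]-7-chloroheptanoic acid
Conditions: LiOH, THF/H2O, 0 °C; then 1 M HCl to pH 3, 0 °C
Reagents that add atoms: lithium hydroxide, [Li+].[OH-]
Why: Hydroxide opens the imide-like N-Boc lactam at the ring carbonyl to the δ-Boc-amino acid, at 0 °C without displacing the primary chloride or epimerising C9.

Step 6
Reactants: 8 (2S)-2-[3-(tert-butoxycarbonylamino)propyl]-7-chloroheptanoic acid
Product: 11 methyl (4S)-4-[3-(tert-butoxycarbonylamino)propyl]-9-chloro-3-oxononanoate, via acyl imidazolide 9 (not isolated), via acylmalonate half-ester 10 (not isolated)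
Conditions: CDI, THF, rt; then KO2CCH2CO2Me, MgCl2, Et3N, THF, rt to 40 °C; 1 M HCl work-up
Reagents that add atoms: potassium methyl malonate, COC(=O)CC(=O)[O-].[K+]
Why: Masamune-type chain extension, in which the acyl imidazolide C-acylates the magnesium enolate of the malonate half-ester and decarboxylation gives the β-keto ester under near-neutral conditions that leave C9 intact.

Step 7
Reactants: 11 methyl (4S)-4-[3-(tert-butoxycarbonylamino)propyl]-9-chloro-3-oxononanoate
Product: 12 methyl (4S)-4-[3-(tert-butoxycarbonylamino)propyl]-9-iodo-3-oxononanoate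
Conditions: NaI, acetone, reflux
Reagents that add atoms: sodium iodide, [Na+].[I-]
Why: Finkelstein exchange turns the robust chloride carried through the earlier steps into the iodide needed for mild alkylation.

Step 8
Reactants: 12 methyl (4S)-4-[3-(tert-butoxycarbonylamino)propyl]-9-iodo-3-oxononanoate (two molecules)
Product: 14 dimethyl (3S,11S)-3,11-bis[3-(tert-butoxycarbonylamino)propyl]-2,10-dioxocyclohexadecane-1,9-dicarboxylate (epimers at the ester-bearing carbons), via linear dimer iodide 13 (not isolated)
Conditions: Cs2CO3, MeCN, 5 mM, 60 °C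
Reagents that add atoms: none
Why: Acetoacetic-ester-type C-alkylation in which each molecule has one nucleophile (C1) and one electrophile (chain terminus), so union can only be head to tail, monomer closure would need an eight-membered ring, and dilution lets the linear dimer close to the 16-membered ring; the C1 centres formed are erased in step 9.

Step 9
Reactants: 14 dimethyl (3S,11S)-3,11-bis[3-(tert-butoxycarbonylamino)propyl]-2,10-dioxocyclohexadecane-1,9-dicarboxylate
Product: 16 macrocyclic bis(Z-enamino ester) (two 3-substituted piperidin-2-ylidene rings B; C9a=C1 bearing CO2Me), via bis-ammonium trifluoroacetate 15 (not isolated)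
Conditions: TFA, CH2Cl2, 0 °C to rt; concentrate; then Et3N, MeOH, 4 Å MS, rt to 50 °C
Reagents that add atoms: none
Why: Acidolysis of both Boc groups and six-membered amine–ketone condensation should give the ester-conjugated, hydrogen-bonded Z enamino esters, with tautomerisation running toward the activated C1 and not toward C9, so C9 is kept and both C1 centres converge to sp2.

Step 10
Reactants: 16 macrocyclic bis(Z-enamino ester)
Product: 17 macrocyclic bis(2,3-cis-piperidine) dimethyl diester (C9 and C9a as in the target; C1 epimers)
Conditions: NaBH(OAc)3, AcOH/MeCN, 0 °C to rt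
Reagents that add atoms: none
Why: Reduction of β-enamino esters with NaBH(OAc)3/AcOH goes by C1 protonation and axial hydride delivery to the cyclic iminium ion anti to the pseudoaxial C9 chain (A(1,2) strain), which should set C9a with its hydrogen cis to C9–H; C1 forms as a mixture that is corrected in step 13.

Step 11
Reactants: 17 macrocyclic bis(2,3-cis-piperidine) dimethyl diester
Product: 18 macrocyclic bis(N-allyl-2,3-cis-piperidine) dimethyl diester
Conditions: allyl bromide, K2CO3, MeCN, 50 °C
Reagents that add atoms: allyl bromide, C=CCBr
Why: SN2 N-allylation of the hindered secondary amines installs C4, C3 and the future C3-methyl carbon, with quaternisation disfavoured by the 2,3-disubstitution.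

Step 12
Reactants: 18 macrocyclic bis(N-allyl-2,3-cis-piperidine) dimethyl diester
Product: 19 macrocyclic bis(cyclopropanol) (each ring A closed as a cis-fused 3-azabicyclo[4.1.0]heptan-6-ol; C9 and C9a as in the target; mixture at C1/C2/C3)
Conditions: ClTi(OiPr)3 (2.4 equiv), c-C5H9MgCl (10 equiv, slow addition), THF, rt; aq work-up
Reagents that add atoms: none
Why: Two equivalents of c-C5H9MgCl convert ClTi(OiPr)3 into the cyclopentene complex (iPrO)2Ti(C5H8), which exchanges its alkene for the terminal alkene of each N-allyl group; the inner carbon C3 of the resulting titanacyclopropane adds to the ester carbonyl C2 held on C1 (intramolecular acyl substitution, loss of methoxide), and the remaining Ti–CH2 bond of the β-titanio ketone closes onto the new ketone to give the titanium cyclopropoxide. The closest known reaction type is the ligand-exchange Kulinkovich cyclopropanation of esters carrying a tethered terminal alkene, N-allyl amino esters included, which gives bicyclo[n.1.0]alkan-1-ols. Ring A closes 6-exo-trig at the ester carbonyl through the C2–C3 bond, and the cyclopropane closes 3-exo-trig through the C2–CH2 bond. The new centres C2 and C3 can only be cis on the three-membered ring, and their sense relative to C1 and C9a need not be controlled because C2 returns to sp2 and C3 is equilibrated in step 13. The selectivity needed is chemoselectivity for the tethered alkene over direct reaction of the cyclopentene complex or the Grignard reagent with the ester, secured by the low reactivity of the 1,2-disubstituted titanacyclopropane, slow addition, and the six-atom tether C2–C1–C9a–N5–C4–C3. The two sites are remote across the 16-membered ring and should react independently, and the tertiary amines and the C9/C9a centres are inert to the reagent.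

Step 13
Reactants: 19 macrocyclic bis(cyclopropanol)
Product: 20 target bis(3-methylquinolizidin-2-one) macrocycle (1R,3S,9S,9aR in both halves)
Conditions: KOH, MeOH/H2O (9:1), rt to 40 °C
Reagents that add atoms: none
Why: Base-induced cyclopropanol ring opening cleaves the C2–CH2 bond toward the primary carbon and protonates it to the C3 methyl while C2 becomes the ketone, and under the same conditions C1 and C3, both α to C2, epimerise by enolisation to the diequatorial 1R,3S arrangement fixed by C9a, with C9 and C9a untouched.

## Compound list

1 | 5-chloropentan-1-ol | OCCCCCCl | starting material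
2 | 5-chloropentanal | O=CCCCCCl | intermediate
3 | tert-butyl 2-oxopiperidine-1-carboxylate | O=C1CCCCN1C(=O)OC(C)(C)C | starting material
4 | tert-butyl 3-(5-chloro-1-hydroxypentyl)-2-oxopiperidine-1-carboxylate (diastereomer mixture) | O=C1C(C(O)CCCCCl)CCCN1C(=O)OC(C)(C)C | intermediate
5 | aldol mesylate: tert-butyl 3-[5-chloro-1-(methylsulfonyloxy)pentyl]-2-oxopiperidine-1-carboxylate | O=C1C(C(OS(C)(=O)=O)CCCCCl)CCCN1C(=O)OC(C)(C)C | intermediate (not isolated)
6 | tert-butyl (3E)-3-(5-chloropentylidene)-2-oxopiperidine-1-carboxylate | ClCCCC/C=C1\CCCN(C(=O)OC(C)(C)C)C1=O | intermediate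
7 | tert-butyl (3S)-3-(5-chloropentyl)-2-oxopiperidine-1-carboxylate | O=C1[C@@H](CCCCCCl)CCCN1C(=O)OC(C)(C)C | intermediate
8 | (2S)-2-[3-(tert-butoxycarbonylamino)propyl]-7-chloroheptanoic acid | OC(=O)[C@@H](CCCCCCl)CCCNC(=O)OC(C)(C)C | intermediate
9 | acyl imidazolide of 8 | O=C([C@@H](CCCCCCl)CCCNC(=O)OC(C)(C)C)n1ccnc1 | intermediate (not isolated)
10 | acylmalonate half-ester: (4S)-4-[3-(tert-butoxycarbonylamino)propyl]-9-chloro-2-(methoxycarbonyl)-3-oxononanoic acid (held as its magnesium salt) | COC(=O)C(C(=O)O)C(=O)[C@@H](CCCCCCl)CCCNC(=O)OC(C)(C)C | intermediate (not isolated)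
11 | methyl (4S)-4-[3-(tert-butoxycarbonylamino)propyl]-9-chloro-3-oxononanoate | COC(=O)CC(=O)[C@@H](CCCCCCl)CCCNC(=O)OC(C)(C)C | intermediate
12 | methyl (4S)-4-[3-(tert-butoxycarbonylamino)propyl]-9-iodo-3-oxononanoate | COC(=O)CC(=O)[C@@H](CCCCCI)CCCNC(=O)OC(C)(C)C | intermediate
13 | linear dimer iodide (C1 of one unit alkylated by the chain terminus of the other; one free CH2 β-keto ester, one iodide) | COC(=O)CC(=O)[C@@H](CCCCCC(C(=O)OC)C(=O)[C@@H](CCCCCI)CCCNC(=O)OC(C)(C)C)CCCNC(=O)OC(C)(C)C | intermediate (not isolated)
14 | dimethyl (3S,11S)-3,11-bis[3-(tert-butoxycarbonylamino)propyl]-2,10-dioxocyclohexadecane-1,9-dicarboxylate (epimers at C1/C9 of the carbocycle) | COC(=O)C1C(=O)[C@H](CCCNC(=O)OC(C)(C)C)CCCCCC(C(=O)OC)C(=O)[C@H](CCCNC(=O)OC(C)(C)C)CCCCC1 | intermediate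
15 | bis-ammonium trifluoroacetate of the macrocyclic bis(δ-amino β-keto ester) | COC(=O)C1C(=O)[C@H](CCC[NH3+])CCCCCC(C(=O)OC)C(=O)[C@H](CCC[NH3+])CCCCC1.[O-]C(=O)C(F)(F)F.[O-]C(=O)C(F)(F)F | intermediate (not isolated)
16 | macrocyclic bis(Z-enamino ester): two (3S)-piperidin-2-ylidene rings B whose exocyclic C9a=C1 bonds carry CO2Me (N–H cis to the ester), linked head to tail by two pentamethylene chains | COC(=O)/C1=C2\NCCC[C@@H]2CCCCC/C(C(=O)OC)=C3/NCCC[C@@H]3CCCCC1 | intermediate
17 | macrocyclic bis(2,3-cis-piperidine) dimethyl diester (C9 S, C9a R, C9–H cis to C9a–H; C1 epimers) | COC(=O)C1[C@@H]2NCCC[C@@H]2CCCCCC(C(=O)OC)[C@@H]3NCCC[C@@H]3CCCCC1 | intermediate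
18 | macrocyclic bis(N-allyl-2,3-cis-piperidine) dimethyl diester (C9 S, C9a R; C1 epimers) | COC(=O)C1[C@@H]2N(CC=C)CCC[C@@H]2CCCCCC(C(=O)OC)[C@@H]3N(CC=C)CCC[C@@H]3CCCCC1 | intermediate
19 | macrocyclic bis(cyclopropanol): in each half C2 (tertiary OH), C3 and a new CH2 form a cyclopropane cis-fused to ring A (3-azabicyclo[4.1.0]heptan-6-ol); C9 S, C9a R; mixture at C1/C2/C3 | OC12CC1CN3CCC[C@@H]4CCCCCC5[C@@H]6N(CC7CC57O)CCC[C@@H]6CCCCCC2[C@@H]43 | intermediate
20 | target: C2-symmetric bis(3-methylquinolizidin-2-one) macrocycle, 1R,3S,9S,9aR in both halves | C[C@H]1CN2CCC[C@@H]3CCCCC[C@H]4C(=O)[C@@H](C)CN5CCC[C@H](CCCCC[C@@H](C1=O)[C@@H]32)[C@H]45 | target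

## Step count and risks

Total step count: 13. Longest linear sequence: 13 steps (1 to 20; compound 3 enters at step 2, and step 8 joins two molecules of 12).

Steps most likely to fail:

Step 12. The alkene exchange on titanium may stop at one site, the allylic amine may be lost by β-elimination from the titanacyclopropane, or the Grignard reagent may add directly to the esters. Fallback (acyl radical route, known chemistry): setting out from 18, treatment with Me2AlSePh (from AlMe3 and PhSeH, CH2Cl2, 0 °C to rt) should convert both methyl esters into the macrocyclic bis(Se-phenyl selenoester) F1. Slow addition of Bu3SnH/AIBN in benzene at 80 °C should then generate the two acyl radicals, which close 6-exo-trig onto the inner carbon of the N-allyl groups (C2–C3) and are reduced at the exocyclic carbon to the C3 methyl. Brief K2CO3/MeOH equilibration of C1 and C3 brings the material back to the route at 20, bypassing 19.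

Step 8. Chain growth to linear oligomers may outrun ring closure of the linear dimer, or O-alkylation may compete. Fallback (stepwise assembly, ring closure purely intramolecular): setting out from 7, NaI in acetone should give tert-butyl (3S)-3-(5-iodopentyl)-2-oxopiperidine-1-carboxylate F2. The chloro keto ester 11, whose chloride is inert at room temperature, is C-alkylated with F2 (K2CO3, acetone, rt) to the keto ester–lactam F3. Excess LiCH2CO2Me (from LiN(iPr)2 and methyl acetate, THF, −78 °C) first masks the existing β-keto ester as its enolate and then opens the N-Boc lactam to a second β-keto ester, giving the chloro linear dimer F4. NaI in acetone then gives 13, this time isolated, where the fallback rejoins the route; Cs2CO3 at high dilution closes it to 14.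

Step 10. Hydride may be delivered to the wrong face at one of the two C9a centres inside the macrocycle, or reduction of the tetrasubstituted enamino esters may stall. Fallback (ring B and C9a set on the monomer, then cyclodimerisation of the finished piperidine): setting out from 11, TFA then Et3N should give methyl (2Z)-2-[(3S)-3-(5-chloropentyl)piperidin-2-ylidene]acetate F5, a trisubstituted enamino ester. NaBH(OAc)3/AcOH reduction gives methyl 2-[(2S,3S)-3-(5-chloropentyl)piperidin-2-yl]acetate F6 (2,3-cis), which can be purified and assigned at this simple stage. Allyl bromide/K2CO3 gives the N-allyl chloro ester F7, and NaI in acetone gives the N-allyl iodo ester F8, used at once. LiN(iPr)2 in THF at −78 °C to rt under high dilution should effect head-to-tail cyclodimerisation by ester-enolate alkylation and return to the route at 18.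

Further compounds
F1 | step 12 | macrocyclic bis(Se-phenyl selenoester) corresponding to 18 | O=C([Se]c1ccccc1)C1[C@@H]2N(CC=C)CCC[C@@H]2CCCCCC(C(=O)[Se]c2ccccc2)[C@@H]2N(CC=C)CCC[C@@H]2CCCCC1
F2 | step 8 | tert-butyl (3S)-3-(5-iodopentyl)-2-oxopiperidine-1-carboxylate | O=C1[C@@H](CCCCCI)CCCN1C(=O)OC(C)(C)C
F3 | step 8 | keto ester–lactam: 11 alkylated at C1 by the pentyl chain of the N-Boc lactam unit | COC(=O)C(CCCCC[C@H]1CCCN(C(=O)OC(C)(C)C)C1=O)C(=O)[C@@H](CCCCCCl)CCCNC(=O)OC(C)(C)C
F4 | step 8 | chloro linear dimer (chloride analogue of 13) | COC(=O)CC(=O)[C@@H](CCCCCC(C(=O)OC)C(=O)[C@@H](CCCCCCl)CCCNC(=O)OC(C)(C)C)CCCNC(=O)OC(C)(C)C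
F5 | step 10 | methyl (2Z)-2-[(3S)-3-(5-chloropentyl)piperidin-2-ylidene]acetate | COC(=O)/C=C1\NCCC[C@@H]1CCCCCCl
F6 | step 10 | methyl 2-[(2S,3S)-3-(5-chloropentyl)piperidin-2-yl]acetate (2,3-cis) | COC(=O)C[C@@H]1NCCC[C@@H]1CCCCCCl
F7 | step 10 | methyl 2-[(2S,3S)-1-allyl-3-(5-chloropentyl)piperidin-2-yl]acetate | COC(=O)C[C@@H]1N(CC=C)CCC[C@@H]1CCCCCCl
F8 | step 10 | methyl 2-[(2S,3S)-1-allyl-3-(5-iodopentyl)piperidin-2-yl]acetate | COC(=O)C[C@@H]1N(CC=C)CCC[C@@H]1CCCCCI
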